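**Retrosynthetic overview**
1. The 9-angelate and the isopropenyl alkene go on last. The 8α,9α-diol comes from α-face osmylation of a C8=C9 alkene. That alkene and the C7 side chain arise together when a 9-oxygenated gem-dimethylcyclopropane (C7–C8–C11) is opened with acid.
2. Ring A is cut at C2–C3 and C4–C5 (Diels–Alder). The diene is C2=C1–C10=C5, which carries a silyloxy group on C2 and is semicyclic on ring B. The dienophile is (E)-1-nitropropene, whose nitro group on C3 is a removable activator.
3. Enabling feature: in ring A the oxygen-bearing C2 and the quaternary C5 stand 1,4 to each other, joined by C1–C10 on one side and by the propene unit C3–C4(–C15) on the other. In ring B the isopropenyl carbon C7 and the carbinol C8 are neighbours, so C11 can be tied back to C8 as a cyclopropane that closes the β face.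
4. Order of rings: ring B and the temporary cyclopropane are bought in (+)-3-carene. Ring A is closed in the key step, and the cyclopropane is opened only after C10 has been set.
5. The diene is made from 3-carene by allylic oxidation, α-iodination, reduction and silylation, Suzuki vinylation and enol silylation.

Key step: step 8

Remark: the carbon numbering of the target is used for every intermediate. Ring A is C1–C5 and C10; ring B is C5–C10; C11–C13 is the side chain on C7; C14 is the methyl on C5; C15 is the methyl on C4. β is the face of C14 and α is the face of H-10.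

Step 1
Reactants: 1 (+)-3-carene, (1S,6R)-3,7,7-trimethylbicyclo[4.1.0]hept-3-ene
Product: 2 car-3-en-5-one (4,7,7-trimethylbicyclo[4.1.0]hept-3-en-2-one; ketone at C9, cyclopropane C7–C8–C11 on the β face as in 1)
Conditions: t-BuOOH (decane, 5 equiv), Rh2(cap)4 (dirhodium tetracaprolactamate, 1 mol%), K2CO3, CH2Cl2, rt
Reagents that add atoms: tert-butyl hydroperoxide, CC(C)(C)OO
Why: Dirhodium-caprolactamate/hydroperoxide allylic oxidation should convert the ring CH2 next to the unsubstituted alkene carbon into the ketone, as 1-methylcyclohexene gives 3-methylcyclohexenone, and it leaves both cyclopropane stereocentres untouched.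

Step 2
Reactants: 2 car-3-en-5-one
Product: 3 4-iodocar-3-en-5-one (iodine on C10)
Conditions: I2 (2 equiv), pyridine/CH2Cl2 1:1, 0 °C to rt, dark
Reagents that add atoms: iodine, II
Why: α-Iodination of an enone by addition–elimination (pyridine adds at C5, the enolate is iodinated at C10, pyridine leaves) is known for 3-methylcyclohex-2-enones, and the basic medium spares the cyclopropyl ketone.

Step 3
Reactants: 3 4-iodocar-3-en-5-one
Product: 4 4-iodocar-3-en-5-ol with 9β-OH (hydroxyl cis to the cyclopropane)
Conditions: NaBH4, CeCl3·7H2O, MeOH, –20 °C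
Reagents that add atoms: none
Why: In this Luche 1,2-reduction the hydride should reach C9 from the α face, anti to the gem-dimethylcyclopropane, to give the 9β-alcohol, a centre that serves only as a later leaving group.

Step 4
Reactants: 4 4-iodocar-3-en-5-ol
Product: 5 9β-tert-butyldimethylsilyl ether of 4
Conditions: TBSCl, imidazole, DMAP (cat.), DMF, 40 °C
Reagents that add atoms: tert-butyldimethylsilyl chloride, CC(C)(C)[Si](C)(C)Cl
Why: Standard imidazole-promoted O-silylation blocks the carbinol, so that no lactol can form with the aldehyde of step 5 and palladium has no allylic ester to ionise.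

Step 5
Reactants: 5 vinyl iodide; 6 (E)-2-ethoxyvinylboronic acid pinacol ester
Product: 8 2-(ring-B-alkenyl)acetaldehyde (C10–CH2–CHO, C5=C10 alkene kept, 9β-OTBS), via ethoxydiene 7 (not isolated)
Conditions: Pd(dppf)Cl2 (5 mol%), Cs2CO3, THF/H2O, 60 °C; then AcOH to pH 4, rt
Reagents that add atoms: water, O
Why: Suzuki–Miyaura coupling of the vinyl iodide attaches C1–C2, and mild acid hydrolysis of the dienyl ethyl ether (protonation at C1, water at C2) should give the β,γ-unsaturated aldehyde without touching the silyl ether.

Step 6
Reactants: 8 aldehyde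
Product: 9 (E)-1-triethylsilyloxy diene C2(OTES)=C1–C10=C5(CH3), 9β-OTBS, cyclopropane β
Conditions: TESOTf, Et3N, CH2Cl2, –78 °C to rt
Reagents that add atoms: triethylsilyl trifluoromethanesulfonate, CC[Si](CC)(CC)OS(=O)(=O)C(F)(F)F
Why: Soft enolisation (silyl triflate/amine) removes a doubly activated C1 hydrogen so that only the C2=C1–C10=C5 diene can form, and the E enol ether should prevail because in the Z isomer the silyloxy group collides with the substituents of the fully substituted ring alkene, any Z isomer being a spectator in step 8.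

Step 7
Reactants: 10 1-nitropropan-2-ol (racemic)
Product: 12 (E)-1-nitroprop-1-ene, via mesylate 11 (not isolated)
Conditions: MsCl, Et3N (2.2 equiv), CH2Cl2, 0 °C
Reagents that add atoms: none
Why: Mesylation followed by E1cB elimination of a β-nitro alcohol should give the thermodynamically preferred E nitroalkene.

Step 8
Reactants: 9 silyloxy diene; 12 (E)-1-nitroprop-1-ene
Product: 13 2α-triethylsilyloxy-3α-nitro-9β-tert-butyldimethylsilyloxy-8,11-cycloeremophil-1(10)-ene (4β-CH3, 5β-CH3, cyclopropane β)
Conditions: 12 (4 equiv), BHT (cat.), PhMe (2 M), sealed tube, 85 °C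
Reagents that add atoms: none
Why: This is a concerted but asynchronous normal-electron-demand [4π+2π] Diels–Alder cycloaddition, and the closest known type is the thermal addition of nitroalkenes to 1-silyloxy-1,3-dienes with the nitro group as a removable regiocontrol element. Ring A closes in one intermolecular, suprafacial–suprafacial six-centre event that makes C4–C5 (the more advanced bond) and C2–C3 and leaves the C1=C10 alkene. Regiochemistry is secured by the substrate: the C2 silyloxy donor and the C9 branch on C10 put the largest HOMO coefficient on C5, which pairs with the methyl-bearing β-carbon of the nitroalkene, the site of the largest LUMO coefficient. The configuration at C5 comes from ring B, because the gem-dimethylcyclopropane and the 9β-OTBS group close the β face, so the dienophile adds to the α face and C14 is pushed β, cis to C11. C2 follows from the E enol ether (the outside silyloxy group ends trans to the inside C14, hence α), C4 follows from the E nitroalkene in the endo-nitro transition state (methyl exo, hence β and cis to C14), and the temporary C3 centre carries an α nitro group. The step needs regio-, endo- and facial selectivity at a hindered diene terminus that bears an inside methyl, which is why a small, strongly activated dienophile is used in excess with a radical inhibitor.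

Step 9
Reactants: 13 nitro adduct
Product: 15 2α-hydroxy-9β-tert-butyldimethylsilyloxy-8,11-cycloeremophil-1(10)-ene, via triethylsilyl ether 14 (not isolated)
Conditions: Bu3SnH (4 equiv), AIBN (0.3 equiv, portions), PhMe, 110 °C; evaporate; then PPTS (cat.), MeOH, 0 °C to rt
Reagents that add atoms: none
Why: Radical denitration with tin hydride (stannyl radical adds to the nitro oxygen, C–N cleavage, hydrogen transfer to C3) erases the activator without touching C2 or C4, and the following PPTS methanolysis should remove only the more labile triethylsilyl ether.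

Step 10
Reactants: 15 allylic alcohol
Product: 16 2α-hydroxy-9β-tert-butyldimethylsilyloxy-10αH-8,11-cycloeremophilane (trans ring fusion)
Conditions: [Ir(cod)(PCy3)(py)]PF6 (5 mol%), H2 (1 atm), CH2Cl2, rt
Reagents that add atoms: none
Why: In this hydroxyl-directed homogeneous hydrogenation the cationic iridium centre binds the pseudoaxial 2α-OH and should deliver both hydrogens to the α face of C1=C10, which sets 10α-H, and no other alkene is present because the isopropenyl group is still masked as the cyclopropane.

Step 11
Reactants: 16 alcohol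
Product: 17 2α-acetate of 16
Conditions: Ac2O, pyridine, DMAP (cat.), CH2Cl2, rt
Reagents that add atoms: acetic anhydride, CC(=O)OC(C)=O
Why: DMAP-catalysed acetylation of the only free hydroxyl installs the C2 acetate of the target with retention.

Step 12
Reactants: 17 acetate
Product: 18 2α-acetoxy-11-hydroxy-10αH-eremophil-8-ene (C8=C9 alkene, C7β–C(CH3)2OH)
Conditions: HClO4 (aq., cat.), THF/H2O 4:1, 0 °C to rt
Reagents that add atoms: water, O
Why: This is a cyclopropylcarbinyl-to-homoallyl cation rearrangement, the reaction type of the acid opening of 3,5-cyclosteroid ethers. The axial 9β-silyloxy group ionises, the strained C8–C11 bond opens toward the tertiary C11 cation and water captures it, while C7 keeps its configuration because its bond to C11 is never broken.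

Step 13
Reactants: 18 homoallylic alcohol
Product: 19 2α-acetoxy-10αH-eremophilane-8α,9α,11-triol
Conditions: OsO4 (4 mol%), NMO, acetone/H2O, rt
Reagents that add atoms: N-methylmorpholine N-oxide, C[N+]1([O-])CCOCC1; water, O
Why: Catalytic OsO4/NMO syn-dihydroxylation of the only alkene should occur on the α face, anti to C14 and to the pseudoaxial C7 side chain, and so sets 8α-OH and 9α-OH together.

Step 14
Reactants: 19 triol; 20 angelic acid, (Z)-2-methylbut-2-enoic acid
Product: 22 2α-acetoxy-9α-angeloyloxy-10αH-eremophilane-8α,11-diol, via mixed anhydride 21 (not isolated)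
Conditions: 20, 2,4,6-Cl3C6H2COCl, Et3N, PhMe, rt; then 19, 75 °C
Reagents that add atoms: none
Why: Yamaguchi esterification without a nucleophilic catalyst keeps the Z alkene of the angelate, and the equatorial 9α-OH should react in preference to the axial 8α-OH next to the bulky C7 group and to the inert tertiary alcohol.

Step 15
Reactants: 22 diol
Product: 23 target, 2α-acetoxy-9α-angeloyloxy-8α-hydroxy-10αH-eremophil-11-ene
Conditions: Ph2S[OC(CF3)2Ph]2 (1.1 equiv), CH2Cl2, –50 °C to –10 °C
Reagents that add atoms: none
Why: In this sulfurane dehydration the tertiary C11 alcohol exchanges and ionises far faster than the hindered secondary 8α-OH, and the proton should be lost from a methyl group rather than from C7–H, which aligns with the leaving group only in the rotamer that buries it under C14, so the isopropenyl group forms.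

**Compound list**
1 | (+)-3-carene | CC1=CC[C@@H]2[C@H](C1)C2(C)C | starting material
2 | car-3-en-5-one | CC1=CC(=O)[C@@H]2[C@H](C1)C2(C)C | intermediate
3 | 4-iodocar-3-en-5-one | CC1=C(I)C(=O)[C@@H]2[C@H](C1)C2(C)C | intermediate
4 | 4-iodocar-3-en-5-ol (9β-OH) | CC1=C(I)[C@@H](O)[C@@H]2[C@H](C1)C2(C)C | intermediate
5 | TBS ether of 4 | CC1=C(I)[C@@H](O[Si](C)(C)C(C)(C)C)[C@@H]2[C@H](C1)C2(C)C | intermediate
6 | (E)-2-ethoxyvinylboronic acid pinacol ester | CCO/C=C/B1OC(C)(C)C(C)(C)O1 | starting material
7 | (E)-ethoxydiene | CC1=C(/C=C/OCC)[C@@H](O[Si](C)(C)C(C)(C)C)[C@@H]2[C@H](C1)C2(C)C | intermediate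
8 | β,γ-unsaturated aldehyde | CC1=C(CC=O)[C@@H](O[Si](C)(C)C(C)(C)C)[C@@H]2[C@H](C1)C2(C)C | intermediate
9 | (E)-triethylsilyloxy diene | CC1=C(/C=C/O[Si](CC)(CC)CC)[C@@H](O[Si](C)(C)C(C)(C)C)[C@@H]2[C@H](C1)C2(C)C | intermediate
10 | 1-nitropropan-2-ol (racemic) | CC(O)C[N+](=O)[O-] | starting material
11 | 1-nitropropan-2-yl methanesulfonate (racemic) | CC(C[N+](=O)[O-])OS(C)(=O)=O | intermediate
12 | (E)-1-nitroprop-1-ene | C/C=C/[N+](=O)[O-] | intermediate
13 | Diels–Alder adduct | C[C@H]1[C@H]([N+](=O)[O-])[C@H](O[Si](CC)(CC)CC)C=C2[C@@H](O[Si](C)(C)C(C)(C)C)[C@@H]3[C@H](C[C@]12C)C3(C)C | intermediate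
14 | denitrated triethylsilyl ether | C[C@H]1C[C@H](O[Si](CC)(CC)CC)C=C2[C@@H](O[Si](C)(C)C(C)(C)C)[C@@H]3[C@H](C[C@]12C)C3(C)C | intermediate
15 | 2α-allylic alcohol | C[C@H]1C[C@H](O)C=C2[C@@H](O[Si](C)(C)C(C)(C)C)[C@@H]3[C@H](C[C@]12C)C3(C)C | intermediate
16 | trans-fused 2α-alcohol | C[C@H]1C[C@H](O)C[C@H]2[C@@H](O[Si](C)(C)C(C)(C)C)[C@@H]3[C@H](C[C@]12C)C3(C)C | intermediate
17 | 2α-acetate | C[C@H]1C[C@H](OC(C)=O)C[C@H]2[C@@H](O[Si](C)(C)C(C)(C)C)[C@@H]3[C@H](C[C@]12C)C3(C)C | intermediate
18 | 2α-acetoxy-11-hydroxyeremophil-8-ene | C[C@H]1C[C@H](OC(C)=O)C[C@H]2C=C[C@H](C[C@]12C)C(C)(C)O | intermediate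
19 | 8α,9α,11-triol | C[C@H]1C[C@H](OC(C)=O)C[C@H]2[C@H](O)[C@H](O)[C@H](C[C@]12C)C(C)(C)O | intermediate
20 | angelic acid | C/C=C(/C)C(=O)O | starting material
21 | angelic 2,4,6-trichlorobenzoic anhydride | C/C=C(/C)C(=O)OC(=O)c1c(Cl)cc(Cl)cc1Cl | intermediate
22 | 9α-angelate 8α,11-diol | C[C@H]1C[C@H](OC(C)=O)C[C@H]2[C@H](OC(=O)/C(C)=C\C)[C@H](O)[C@H](C[C@]12C)C(C)(C)O | intermediate
23 | target | C=C(C)[C@H]1C[C@]2(C)[C@@H](C)C[C@H](OC(C)=O)C[C@H]2[C@H](OC(=O)/C(C)=C\C)[C@@H]1O | target

Total step count: 15. Longest linear sequence: 14 (steps 1–6 and 8–15).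

**Steps most likely to fail**

1. **Step 8.** The diene may reach the s-cis conformation only with difficulty because of the inside C14 methyl. The nitroalkene could then polymerise before it adds, or endo control at C4 could erode.
   Fallback: this sets out from 9. A Lewis-acid-promoted Diels–Alder reaction with (E)-crotonaldehyde (Me2AlCl, CH2Cl2, –78 °C; same regio-, endo- and facial logic) would give the 3α-formyl adduct F1. Tsuji–Wilkinson decarbonylation with RhCl(PPh3)3 (PhMe, reflux) would replace the formyl group by hydrogen. The route is rejoined at 14, which is taken through the PPTS/MeOH part of step 9.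

2. **Step 15.** The sulfurane may also activate the free 8α-OH, or the C11 cation may lose the proton from C7 and shift the alkene into the tetrasubstituted position.
   Fallback: this sets out from 19. The cis-diol would be tied up as the 8,9-acetonide F2 (2,2-dimethoxypropane, PPTS). The tertiary alcohol would be eliminated by an anti E2 process (SOCl2, pyridine, –20 °C) to the isopropenyl acetonide F3. The ketal would be removed (80% AcOH, rt) to the 8α,9α-diol F4. The Yamaguchi angeloylation of the equatorial 9α-OH would then be the last step, arriving at 23.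

3. **Step 6.** Kinetic deprotonation may favour the Z enol ether, which is inert in step 8, or the aldehyde may drift into conjugation before it is silylated.
   Fallback: this sets out from 5. Suzuki mono-coupling with (E)-1,2-bis(pinacolatoboryl)ethene (Pd(dppf)Cl2, Cs2CO3) would give the (E)-dienylboronate F5. Chan–Lam-type acetoxylation with Cu(OAc)2/Et3N in air would give the (E)-dienyl acetate F6 with retention. Cleavage with MeLi (2 equiv, –78 °C) to the lithium dienolate and trapping with TESCl would keep the geometry and arrive at 9.

Further compounds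
F1 | step 8 | 3α-formyl Diels–Alder adduct | C[C@H]1[C@H](C=O)[C@H](O[Si](CC)(CC)CC)C=C2[C@@H](O[Si](C)(C)C(C)(C)C)[C@@H]3[C@H](C[C@]12C)C3(C)C
F2 | step 15 | 8α,9α-acetonide of triol 19 | C[C@H]1C[C@H](OC(C)=O)C[C@H]2[C@@H]3OC(C)(C)O[C@@H]3[C@H](C[C@]12C)C(C)(C)O
F3 | step 15 | isopropenyl 8α,9α-acetonide | C[C@H]1C[C@H](OC(C)=O)C[C@H]2[C@@H]3OC(C)(C)O[C@@H]3[C@H](C[C@]12C)C(C)=C
F4 | step 15 | 2α-acetoxy-10αH-eremophil-11-ene-8α,9α-diol | C[C@H]1C[C@H](OC(C)=O)C[C@H]2[C@H](O)[C@H](O)[C@H](C[C@]12C)C(C)=C
F5 | step 6 | (E)-dienylboronic acid pinacol ester | CC1=C(/C=C/B3OC(C)(C)C(C)(C)O3)[C@@H](O[Si](C)(C)C(C)(C)C)[C@@H]2[C@H](C1)C2(C)C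
F6 | step 6 | (E)-dienyl acetate | CC1=C(/C=C/OC(C)=O)[C@@H](O[Si](C)(C)C(C)(C)C)[C@@H]2[C@H](C1)C2(C)C
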